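At early times the birch run loses its fraction left, f = 1 − y (the share of the charged Q not yet in J or D), at 0.246 h⁻¹. The J column already counts D in, so f stands at 63.9% at 4.00 h and at 51.9% at 10.0 h.

| flask | Q | remark | time |
|---|---|---|---|
| birch | 0.075 M | run made earlier |  |
| flask | 0.050 M |  | 2.0 d |
birch run (percent of the Q charged)

| time / h | J / % | D / % |
|---|---|---|
| 0.833 | 18.5 | 4.7 |
| 1.33 | 23.9 | 6.4 |
| 2.00 | 28.1 | 15.3 |
| 2.50 | 30.2 | 17.8 |
| 4.00 | 36.1 | 29.8 |
| 6.00 | 40.3 | 34.7 |
| 10.0 | 48.1 | 46.7 |

(each reading ± 1 percentage point)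
1. J and D together at 2.0 d, in percent of the Q charged
2. concentration of J in solution at 2.0 d, in percent of saturation
- for J the D are counted in
- as a solid, counted per litre of solution: D

Between these two readings ln f gives the tail constant, an apparent first-order constant read from the J column, 0.0347 h⁻¹, which is slower than the early slope. A second way reads the same constant from the D column and gives 0.0459 h⁻¹. The two part, and the D column cheats: over those hours D gained 17 percentage points and J gained 12 points, the excess being dissolved J turning to crystal, as J − D fell from 6.3 points to 1.4 points.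

Carrying the J-column constant unchanged to the flask, itself an assumption, this reckoning leaves f = 13.9% at 2.0 d, so y is near 86.1%. The last gap in the birch run reads c_J near 1.05 mM, a rough reading given the scatter.

The forecast differs, with 99% and 103%, holding that the loss “stays near 0.27 per hour from 23% to 95%, with no plateau”; here y at the last reading is 48.1%, not 95.

The flask gives 75.7% and 119%.

    Q ⇌ J (K = 0.980, k = 1.00 × 10⁻⁴ s⁻¹)
    Q ⇌ E (K = 2.70, k = 3.70 × 10⁻⁵ s⁻¹)
    Q ⇌ Z (K = 1.20, k = 1.20 × 10⁻⁴ s⁻¹)
    D ⇌ J, rate k4*(cs4 - [J]) while solid is left; crystals form when [J] > cs4 (solubility = 1.10 mM, k = 2.00 × 10⁻⁴ s⁻¹)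
    J → X (k = 4.00 × 10⁻⁷ s⁻¹)
    2 Q → G (k = 8.10 × 10⁻⁵ M⁻¹ s⁻¹)

So f in the flask is 24.3%, not 13.9%, and from y = 49.9% at 10.0 h the tail ran at 0.0190 h⁻¹, slower than 0.0347 h⁻¹. The main reason for the height of y in the flask is the limit of solubility of J: the run without that limit reaches 15.4% against 75.7%. The tail is paced in part by the return of E to Q: the run without that return reaches 51.3%, and E still holds 13.6% at the end. In a neighbour flask, charged with 0.013 M of Q, the same constant again promises f = 13.9%, but f is 46.9%, with 25.4% standing as E.

(The data stem from a simulated flask from invented constants, noise included.)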